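**Assumption:** the SMILES descriptor corresponds to (R) at the carbinol carbon (priorities OH > C(=O)Ar > CH2Ar > H), and catalogue chemicals such as prenyltributylstannane, (TBSO)acetaldehyde and linked-BINOL count as commercially available.

## Retrosynthetic overview

1. Target ⇐ its A-ring bis-MOM ether by a final mild acid deprotection.
2. Key disconnection at Cα–Cβ: a chiral zinc enolate of an A-ring α-hydroxyacetophenone adds 1,6 to a B-ring p-quinone methide made in situ from a 4-hydroxybenzyl tert-butyl carbonate. This new step forms the central C–C bond and sets the only stereocentre (R).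
3. A-ring donor ⇐ resorcinol: MOM protection, ortho-metalation/prenylation, ortho-metalation/addition to TBSOCH2CHO, oxidation, desilylation.
4. B-ring precursor ⇐ 3-bromo-4-hydroxybenzaldehyde: silylation, Stille prenylation, reduction, Boc carbonate, desilylation.
5. No ring is formed; both benzene rings are purchased, and both prenyl groups go in early so that no oxidant or H2 step follows them.

## Route

**Step 1**
Reactants: 1 resorcinol; 2 chloromethyl methyl ether (MOMCl)
Product: 3 1,3-bis(methoxymethoxy)benzene
Conditions: NaH, MOMCl (2.4 equiv each), DMF, 0 °C → rt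
Reagents that add atoms: MOMCl (2), COCCl
Why: Double Williamson O-alkylation (MOM protection); the MOM ethers serve as ortho-directing groups and as acid-labile protection.

**Step 2**
Reactants: 3; 4 prenyl bromide (1-bromo-3-methylbut-2-ene)
Product: 5 1,3-bis(methoxymethoxy)-2-(3-methylbut-2-en-1-yl)benzene
Conditions: n-BuLi, THF, 0 °C → rt, 1 h; CuBr·SMe2 (10 mol %), then 4, −78 °C → rt
Reagents that add atoms: prenyl bromide (4), CC(C)=CCBr
Why: Directed ortho-metalation at the doubly activated C2 position, then copper-assisted SN2 allylation at the primary carbon of prenyl bromide to give the linear prenyl arene.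

**Step 3**
Reactants: 5; 6 (tert-butyldimethylsilyloxy)acetaldehyde
Product: 7 2-[(tert-butyldimethylsilyl)oxy]-1-[2,4-bis(methoxymethoxy)-3-(3-methylbut-2-en-1-yl)phenyl]ethan-1-ol (racemic)
Conditions: s-BuLi, TMEDA, THF, −78 °C, 1 h; then 6, −78 °C; aq NH4Cl
Reagents that add atoms: (TBSO)acetaldehyde (6), O=CCO[Si](C)(C)C(C)(C)C
Why: OMOM-directed ortho-lithiation at C4 (the only ring C–H ortho to an OMOM), kept at −78 °C to avoid benzylic/allylic deprotonation, then 1,2-addition to the aldehyde; the racemic carbinol centre is erased in step 4.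

**Step 4**
Reactants: 7
Product: 8 2-[(tert-butyldimethylsilyl)oxy]-1-[2,4-bis(methoxymethoxy)-3-(3-methylbut-2-en-1-yl)phenyl]ethan-1-one
Conditions: Dess–Martin periodinane, NaHCO3, CH2Cl2, 0 °C → rt
Reagents that add atoms: none
Why: Dess–Martin oxidation of the benzylic alcohol to the aryl ketone under buffered, non-acidic conditions that leave prenyl, MOM and TBS intact.

**Step 5**
Reactants: 8
Product: 9 2-hydroxy-1-[2,4-bis(methoxymethoxy)-3-(3-methylbut-2-en-1-yl)phenyl]ethan-1-one
Conditions: TBAF/AcOH (1:1), THF, 0 °C
Reagents that add atoms: none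
Why: Fluoride desilylation buffered with AcOH so the α-hydroxy ketone never sees free base; MOM and prenyl are inert.

**Step 6**
Reactants: 10 3-bromo-4-hydroxybenzaldehyde; 11 tert-butyldimethylsilyl chloride (TBSCl)
Product: 12 3-bromo-4-[(tert-butyldimethylsilyl)oxy]benzaldehyde
Conditions: imidazole, DMF, rt
Reagents that add atoms: TBSCl (11), CC(C)(C)[Si](C)(C)Cl
Why: Standard phenol silylation; a fluoride-labile group lets the phenol be released later without base or strong acid.

**Step 7**
Reactants: 12; 13 tributyl(3-methylbut-2-en-1-yl)stannane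
Product: 14 4-[(tert-butyldimethylsilyl)oxy]-3-(3-methylbut-2-en-1-yl)benzaldehyde
Conditions: Pd(PPh3)4 (5 mol %), DMF, 95 °C
Reagents that add atoms: prenyltributylstannane (13), CCCC[Sn](CCCC)(CCCC)CC=C(C)C
Why: Stille cross-coupling of the aryl bromide; reductive elimination at the less hindered terminus of the prenyl–Pd species gives the linear prenyl group.

**Step 8**
Reactants: 14
Product: 15 {4-[(tert-butyldimethylsilyl)oxy]-3-(3-methylbut-2-en-1-yl)phenyl}methanol
Conditions: NaBH4, THF/EtOH, 0 °C, 20 min
Reagents that add atoms: none
Why: Chemoselective borohydride reduction of the aldehyde to the benzylic alcohol.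

**Step 9**
Reactants: 15; 16 di-tert-butyl dicarbonate (Boc2O)
Product: 17 tert-butyl {4-[(tert-butyldimethylsilyl)oxy]-3-(3-methylbut-2-en-1-yl)benzyl} carbonate
Conditions: Boc2O (1.5 equiv), DMAP (10 mol %), CH2Cl2, 0 °C → rt
Reagents that add atoms: Boc2O (16), CC(C)(C)OC(=O)OC(=O)OC(C)(C)C
Why: DMAP-catalysed alkoxycarbonylation of the primary alcohol; the tert-butyl carbonate is the leaving group that later fragments to CO2 and t-BuO−.

**Step 10**
Reactants: 17
Product: 18 tert-butyl [4-hydroxy-3-(3-methylbut-2-en-1-yl)benzyl] carbonate
Conditions: TBAF/AcOH (1.1:1.5 equiv), THF, 0 °C; pH 6 buffer work-up, Florisil filtration, used the same day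
Reagents that add atoms: none
Why: Buffered fluoride desilylation releases the neutral phenol (never the phenoxide), so the 1,6-elimination to the quinone methide is not triggered before step 11.

**Step 11 (key step)**
Reactants: 9 (2.0 equiv, excess recovered); 18 (1.0 equiv)
Product: 19 (R)-1-[2,4-bis(methoxymethoxy)-3-(3-methylbut-2-en-1-yl)phenyl]-2-hydroxy-3-[4-hydroxy-3-(3-methylbut-2-en-1-yl)phenyl]propan-1-one
Conditions: (S,S)-linked-BINOL [(S,S)-3,3″-oxybis(methylene)-bis(1,1′-bi-2-naphthol)] (5 mol %), Et2Zn (20 mol %), 3 Å MS, THF, −20 → 0 °C; 18 added by syringe pump over 8 h under a slow Ar sweep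
Reagents that add atoms: none besides the two reactants (18, CC(C)=CCc1cc(COC(=O)OC(C)(C)C)ccc1O, delivers the 4-hydroxy-3-prenylbenzyl unit; CO2 and t-BuOH are lost)
Why: Proposed new method: a catalytic asymmetric direct 1,6-conjugate addition of an unprotected α-hydroxy ketone to a δ-unsubstituted p-quinone methide made in situ by a decarboxylative "traceless-base" elimination — the basic Zn–aryloxide sites of the catalyst convert 9 into a rigid chelated zinc enediolate (α-O and 2′-OMOM on zinc) and 18 into its zinc phenoxide, which expels tert-butyl carbonate (→ CO2 + t-BuO–Zn, regenerating the base, so no stoichiometric base or acid is present) to give 2-prenyl-4-methylenecyclohexa-2,5-dienone; the enolate face left open by the ligand attacks the exocyclic CH2, re-aromatisation makes C–C formation irreversible, and because the electrophilic carbon is not stereogenic only enolate-face selection matters, so the (S,S)-ligand is expected by analogy to give (R) (to be confirmed by chiral HPLC/Mosher analysis); closest known reaction type: Et2Zn/linked-BINOL direct asymmetric Michael addition of 2-hydroxy-2′-methoxyacetophenone to β-unsubstituted vinyl ketones, together with base-triggered 1,6-additions to in situ-generated p-quinone methides.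

**Step 12**
Reactants: 19
Product: 20 glycybridin C, (R)-1-[2,4-dihydroxy-3-(3-methylbut-2-en-1-yl)phenyl]-2-hydroxy-3-[4-hydroxy-3-(3-methylbut-2-en-1-yl)phenyl]propan-1-one
Conditions: 3 M aq HCl/MeOH (1:5), rt → 35 °C, monitored to completion
Reagents that add atoms: none
Why: Acid-catalysed MOM acetal hydrolysis; dilute acid at ≤35 °C is expected neither to cyclise the o-prenylphenols to chromans nor to enolise the α-ketol, so the (R) centre is retained.

## Compound list

1 | resorcinol | Oc1cccc(O)c1 | starting material
2 | chloromethyl methyl ether | COCCl | starting material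
3 | 1,3-bis(methoxymethoxy)benzene | COCOc1cccc(OCOC)c1 | intermediate
4 | prenyl bromide | CC(C)=CCBr | starting material
5 | 1,3-bis(methoxymethoxy)-2-prenylbenzene | COCOc1cccc(OCOC)c1CC=C(C)C | intermediate
6 | (tert-butyldimethylsilyloxy)acetaldehyde | O=CCO[Si](C)(C)C(C)(C)C | starting material
7 | 2-(TBSO)-1-[2,4-bis(MOMO)-3-prenylphenyl]ethan-1-ol (racemic) | CC(C)=CCc1c(OCOC)ccc(C(O)CO[Si](C)(C)C(C)(C)C)c1OCOC | intermediate
8 | 2-(TBSO)-1-[2,4-bis(MOMO)-3-prenylphenyl]ethan-1-one | CC(C)=CCc1c(OCOC)ccc(C(=O)CO[Si](C)(C)C(C)(C)C)c1OCOC | intermediate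
9 | 2-hydroxy-1-[2,4-bis(MOMO)-3-prenylphenyl]ethan-1-one | CC(C)=CCc1c(OCOC)ccc(C(=O)CO)c1OCOC | intermediate
10 | 3-bromo-4-hydroxybenzaldehyde | O=Cc1ccc(O)c(Br)c1 | starting material
11 | tert-butyldimethylsilyl chloride | CC(C)(C)[Si](C)(C)Cl | starting material
12 | 3-bromo-4-(TBSO)benzaldehyde | O=Cc1ccc(O[Si](C)(C)C(C)(C)C)c(Br)c1 | intermediate
13 | tributyl(3-methylbut-2-en-1-yl)stannane | CCCC[Sn](CCCC)(CCCC)CC=C(C)C | starting material
14 | 4-(TBSO)-3-prenylbenzaldehyde | CC(C)=CCc1cc(C=O)ccc1O[Si](C)(C)C(C)(C)C | intermediate
15 | [4-(TBSO)-3-prenylphenyl]methanol | CC(C)=CCc1cc(CO)ccc1O[Si](C)(C)C(C)(C)C | intermediate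
16 | di-tert-butyl dicarbonate | CC(C)(C)OC(=O)OC(=O)OC(C)(C)C | starting material
17 | tert-butyl [4-(TBSO)-3-prenylbenzyl] carbonate | CC(C)=CCc1cc(COC(=O)OC(C)(C)C)ccc1O[Si](C)(C)C(C)(C)C | intermediate
18 | tert-butyl (4-hydroxy-3-prenylbenzyl) carbonate | CC(C)=CCc1cc(COC(=O)OC(C)(C)C)ccc1O | intermediate
19 | (R)-1-[2,4-bis(MOMO)-3-prenylphenyl]-2-hydroxy-3-(4-hydroxy-3-prenylphenyl)propan-1-one | CC(C)=CCc1cc(C[C@@H](O)C(=O)c2ccc(OCOC)c(CC=C(C)C)c2OCOC)ccc1O | intermediate
20 | glycybridin C | CC(C)=CCc1cc(C[C@@H](O)C(=O)c2ccc(O)c(CC=C(C)C)c2O)ccc1O | target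

## Summary

Total steps: 12. Longest linear sequence: 7 (steps 1–5, 11, 12; the B-ring branch 6–10, 11, 12 is also 7).

**Three steps most likely to fail**

1. **Step 11 (proposed new reaction).** Risks are oligomerisation or O-alkylation of the unhindered quinone methide, over-benzylation of the product phenol, and poor chelation by the hindered 2′-OMOM.
   Fallback (known chemistry, different approach): make the stereocentre by late enolate oxidation instead of C–C formation.
   - Lithiated 5 + N-methoxy-N-methylacetamide gives the A-ring methyl ketone.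
   - Claisen–Schmidt condensation (KOH, EtOH) with 4-(methoxymethoxy)-3-prenylbenzaldehyde gives the chalcone.
   - Conjugate reduction with Stryker's reagent gives the dihydrochalcone, leaving the prenyls untouched.
   - Davis asymmetric enolate hydroxylation (NaHMDS, THF, −78 °C, then the (−)-(8,8-dichlorocamphorylsulfonyl)oxaziridine enantiomer, expected by analogy to give R) installs the hydroxyl.
   - HCl/MeOH removes the MOM groups.

2. **Step 10 (isolation of 18).** The free-phenol benzylic carbonate is a self-immolative quinone-methide precursor and may decompose on handling.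
   Fallback: switch to a bench-stable sulfone precursor. Convert 15 with PBr3 to the benzyl bromide, displace with sodium p-toluenesulfinate, and desilylate to give 4-hydroxy-3-prenylbenzyl p-tolyl sulfone. This releases the quinone methide only on deprotonation, so step 11 would then need one equivalent of a mild solid base (e.g. K3PO4), which is itself untested with the zinc catalyst.

3. **Step 3 (second metalation).** The benzylic/allylic CH2 of the prenyl group can compete with ring lithiation.
   Fallback: generate the same aryllithium by halogen–metal exchange instead of C–H deprotonation. 4-Bromoresorcinol → bis-MOM ether → LiTMP/prenyl bromide at C3 (between the OMOM groups) → t-BuLi, −78 °C (Br–Li exchange outruns any deprotonation) → addition to 6.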